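**Retrosynthetic overview**

- Feature: in the prenylated indole, the benzo ring (C3a, C4–C7, C7a) carries one substituent only, the prenyl group at C5, and the pyrrole ring carries only the aryl group at C3. C5 is therefore taken from C5 of a 2-aminofuran, and C3 from a tertiary allylic carbinol carbon.
- Key disconnection: both rings of this indole are opened at C3a–C7a and C4–C5, back to an N-Boc 2-amidofuran whose nitrogen carries the tether CH2–C(OH)(Ar)–CH=CH2. The second indole (as its N-triisopropylsilyl derivative) and the tetramethoxybenzene core are carried in intact.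
- The carbinol is cut at the C2–C3 bond (indole numbering) into an N-Boc aminomethyllithium (from its stannane) and an aryl vinyl ketone.
- Amine half: 2-furoic acid, C5 prenylation, Curtius rearrangement, N-stannylmethylation. Ketone half: tetramethoxybenzene, dibromination, single Negishi coupling with the 3-indolylzinc reagent, aryllithium addition to acrolein, oxidation.
- Ring order: the benzo ring and the pyrrole ring of the prenylated indole are formed together in the penultimate step; N-desilylation ends the route.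

Key step: step 9

Assumption: the carbinol centres of 19 and 22 are formed racemic; this is immaterial because both carbons become sp2 later and the target has no stereocentre.

**Route**

Step 1
Reactants: 1 2-furoic acid; 2 prenyl bromide (1-bromo-3-methylbut-2-ene)
Product: 4 5-(3-methylbut-2-en-1-yl)furan-2-carboxylic acid, via lithium 5-lithiofuran-2-carboxylate 3 (not isolated)
Conditions: LiN(iPr)2 (2.2 equiv), THF, −78 °C; then 2, −78 °C to rt; aq HCl work-up
Reagents that add atoms: none
Why: Two equivalents of lithium amide convert the acid into the carboxylate lithiated at C5 (deprotonation of the only free α-position of the furan), and this dianion should be alkylated at carbon by the primary allylic bromide in an SN2 reaction.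

Step 2
Reactants: 4 5-(3-methylbut-2-en-1-yl)furan-2-carboxylic acid
Product: 7 tert-butyl N-[5-(3-methylbut-2-en-1-yl)furan-2-yl]carbamate, via acyl azide 5 (not isolated), via furan-2-yl isocyanate 6 (not isolated)
Conditions: (PhO)2P(O)N3, Et3N, t-BuOH/toluene, 85 °C
Reagents that add atoms: diphenylphosphoryl azide, O=P(N=[N+]=[N-])(Oc1ccccc1)Oc1ccccc1; tert-butanol, CC(C)(C)O
Why: Curtius rearrangement: the acyl azide loses dinitrogen with migration of the furyl group to nitrogen, and the isocyanate is trapped by tert-butanol as the Boc carbamate, the usual entry to 2-amidofurans.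

Step 3
Reactants: 7 tert-butyl N-[5-(3-methylbut-2-en-1-yl)furan-2-yl]carbamate; 8 tributyl(iodomethyl)stannane
Product: 10 tert-butyl N-[5-(3-methylbut-2-en-1-yl)furan-2-yl]-N-[(tributylstannyl)methyl]carbamate, via sodium carbamate 9 (not isolated)
Conditions: NaH, DMF, 0 °C; then 8, 0 °C to rt
Reagents that add atoms: none
Why: N-alkylation (SN2) of the sodium carbamate by the unhindered primary iodide, a known way to place a stannylmethyl group on Boc-protected aminofurans.

Step 4
Reactants: 11 1,2,4,5-tetramethoxybenzene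
Product: 12 1,4-dibromo-2,3,5,6-tetramethoxybenzene
Conditions: Br2 (2.2 equiv), CH2Cl2, 0 °C to rt
Reagents that add atoms: bromine, BrBr
Why: Electrophilic aromatic bromination; the two free ring positions are the only sites and each is activated by two ortho methoxy groups.

Step 5
Reactants: 13 3-bromo-1-(triisopropylsilyl)indole; 12 1,4-dibromo-2,3,5,6-tetramethoxybenzene
Product: 16 3-(4-bromo-2,3,5,6-tetramethoxyphenyl)-1-(triisopropylsilyl)indole, via 3-lithioindole 14 (not isolated), via indol-3-ylzinc chloride 15 (not isolated)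
Conditions: t-BuLi (2 equiv), THF, −78 °C; ZnCl2, −78 °C to rt; then 12 (3 equiv), Pd2(dba)3, SPhos, THF, 65 °C
Reagents that add atoms: none
Why: Bromine–lithium exchange at C3 (the bulky N-silyl group holds the lithium at C3), transmetalation to zinc and Negishi cross-coupling under zerovalent palladium with a biarylphosphine ligand suited to di-ortho-substituted electron-rich bromides; the excess of 12 should hold back a second coupling.

Step 6
Reactants: 16 3-(4-bromo-2,3,5,6-tetramethoxyphenyl)-1-(triisopropylsilyl)indole; 17 acrolein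
Product: 19 racemic 1-{2,3,5,6-tetramethoxy-4-[1-(triisopropylsilyl)indol-3-yl]phenyl}prop-2-en-1-ol, via aryllithium 18 (not isolated)
Conditions: n-BuLi, THF, −78 °C; then 17, −78 °C; aq NH4Cl
Reagents that add atoms: none
Why: Bromine–lithium exchange followed by 1,2-addition of the aryllithium to the aldehyde of acrolein; the carbinol centre is formed without control and is removed in the next step.

Step 7
Reactants: 19 racemic 1-{2,3,5,6-tetramethoxy-4-[1-(triisopropylsilyl)indol-3-yl]phenyl}prop-2-en-1-ol
Product: 20 1-{2,3,5,6-tetramethoxy-4-[1-(triisopropylsilyl)indol-3-yl]phenyl}prop-2-en-1-one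
Conditions: Dess–Martin periodinane, pyridine, CH2Cl2, 0 °C to rt; used at once
Reagents that add atoms: none
Why: Dess–Martin oxidation of the secondary allylic, benzylic alcohol to the aryl vinyl ketone under near-neutral conditions that should leave the N–Si bond and the electron-rich rings untouched.

Step 8
Reactants: 10 tert-butyl N-[5-(3-methylbut-2-en-1-yl)furan-2-yl]-N-[(tributylstannyl)methyl]carbamate; 20 1-{2,3,5,6-tetramethoxy-4-[1-(triisopropylsilyl)indol-3-yl]phenyl}prop-2-en-1-one
Product: 22 racemic tert-butyl N-[5-(3-methylbut-2-en-1-yl)furan-2-yl]-N-(2-hydroxy-2-{2,3,5,6-tetramethoxy-4-[1-(triisopropylsilyl)indol-3-yl]phenyl}but-3-en-1-yl)carbamate, via aminomethyllithium 21 (not isolated)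
Conditions: n-BuLi, THF, −78 °C; then 20, −78 °C; aq NH4Cl at −78 °C
Reagents that add atoms: none
Why: Tin–lithium exchange gives the dipole-stabilised α-amino alkyllithium, a hard nucleophile that should add 1,2 to the enone carbonyl (an addition known for this reagent class with enones and enals), giving the racemic tertiary carbinol whose configuration is irrelevant, while the cold quench keeps the alkoxide from attacking the Boc group.

Step 9
Reactants: 22 racemic tert-butyl N-[5-(3-methylbut-2-en-1-yl)furan-2-yl]-N-(2-hydroxy-2-{2,3,5,6-tetramethoxy-4-[1-(triisopropylsilyl)indol-3-yl]phenyl}but-3-en-1-yl)carbamate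
Product: 26 3-{2,3,5,6-tetramethoxy-4-[5-(3-methylbut-2-en-1-yl)-1H-indol-3-yl]phenyl}-1-(triisopropylsilyl)indole, via oxa-bridged cycloadduct 23 (not isolated), via N-Boc 3-hydroxyindoline 24 (not isolated), via N-Boc indole 25 (not isolated)
Conditions: o-dichlorobenzene (dilute, degassed), 180 °C, microwave or sealed tube
Reagents that add atoms: none
Why: On heating, the electron-rich 2-amidofuran serves as diene and the tethered vinyl group as dienophile in an intramolecular [4+2] cycloaddition that forms C3a–C7a and C4–C5 to give adduct 23; the carbamate nitrogen lone pair then opens the bridge at C7a–O, proton loss and expulsion of the former furan oxygen as water aromatise the six-membered ring to indoline 24, loss of water from the tertiary benzylic C3 carbinol gives N-Boc indole 25, and the Boc group leaves thermally as 2-methylpropene and CO2. The closest known reaction type is the intramolecular Diels–Alder reaction of 2-amidofurans bearing allylic-alcohol tethers, which runs through the same aromatisation cascade to indoles under microwave heating. The benzo ring is closed by the cycloaddition itself (four furan carbons plus the two vinyl carbons), and the five-membered ring is closed in the same event as the ring containing the three-atom tether N1–C2–C3 between furan C2 (C7a) and the internal vinyl carbon (C3a). No stereocentre remains in 26, because the carbinol centre of racemic 22 and all centres of 23, from endo or exo approach alike, are erased by the two dehydrations. The step needs the vinyl group, not the trisubstituted prenyl alkene or an indole C2–C3 bond, to act as dienophile, and needs prenyl at C5 and aryl at C3; only the vinyl group can reach the furan through the three-atom tether, and the 2,5-substitution of the furan together with the aryl group on the carbinol carbon fixes both positions.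

Step 10
Reactants: 26 3-{2,3,5,6-tetramethoxy-4-[5-(3-methylbut-2-en-1-yl)-1H-indol-3-yl]phenyl}-1-(triisopropylsilyl)indole
Product: 27 3-[4-(1H-indol-3-yl)-2,3,5,6-tetramethoxyphenyl]-5-(3-methylbut-2-en-1-yl)-1H-indole (CNP0306547.0)
Conditions: Bu4NF·3H2O, THF, 0 °C to rt
Reagents that add atoms: none
Why: Fluoride-mediated N-desilylation driven by the strength of the Si–F bond; the aryl methyl ethers, the prenyl alkene and both indoles should be inert to fluoride.

**Compound list**

1 | 2-furoic acid | OC(=O)c1ccco1 | starting material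
2 | prenyl bromide (1-bromo-3-methylbut-2-ene) | CC(C)=CCBr | starting material
3 | lithium 5-lithiofuran-2-carboxylate | [Li]c1ccc(o1)C(=O)O[Li] | intermediate
4 | 5-(3-methylbut-2-en-1-yl)furan-2-carboxylic acid | CC(C)=CCc1ccc(o1)C(O)=O | intermediate
5 | 5-(3-methylbut-2-en-1-yl)furan-2-carbonyl azide | CC(C)=CCc1ccc(o1)C(=O)N=[N+]=[N-] | intermediate
6 | 2-isocyanato-5-(3-methylbut-2-en-1-yl)furan | CC(C)=CCc1ccc(o1)N=C=O | intermediate
7 | tert-butyl N-[5-(3-methylbut-2-en-1-yl)furan-2-yl]carbamate | CC(C)=CCc1ccc(o1)NC(=O)OC(C)(C)C | intermediate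
8 | tributyl(iodomethyl)stannane | CCCC[Sn](CCCC)(CCCC)CI | starting material
9 | sodium salt of carbamate 7 | CC(C)=CCc1ccc(o1)[N-]C(=O)OC(C)(C)C.[Na+] | intermediate
10 | tert-butyl N-[5-(3-methylbut-2-en-1-yl)furan-2-yl]-N-[(tributylstannyl)methyl]carbamate | CC(C)=CCc1ccc(o1)N(C[Sn](CCCC)(CCCC)CCCC)C(=O)OC(C)(C)C | intermediate
11 | 1,2,4,5-tetramethoxybenzene | COc1cc(OC)c(OC)cc1OC | starting material
12 | 1,4-dibromo-2,3,5,6-tetramethoxybenzene | COc1c(Br)c(OC)c(OC)c(Br)c1OC | intermediate
13 | 3-bromo-1-(triisopropylsilyl)indole | CC(C)[Si](C(C)C)(C(C)C)n1cc(Br)c2ccccc21 | starting material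
14 | 3-lithio-1-(triisopropylsilyl)indole | CC(C)[Si](C(C)C)(C(C)C)n1cc([Li])c2ccccc21 | intermediate
15 | [1-(triisopropylsilyl)indol-3-yl]zinc chloride | CC(C)[Si](C(C)C)(C(C)C)n1cc([Zn]Cl)c2ccccc21 | intermediate
16 | 3-(4-bromo-2,3,5,6-tetramethoxyphenyl)-1-(triisopropylsilyl)indole | COc1c(Br)c(OC)c(OC)c(-c2cn([Si](C(C)C)(C(C)C)C(C)C)c3ccccc23)c1OC | intermediate
17 | acrolein | C=CC=O | starting material
18 | {2,3,5,6-tetramethoxy-4-[1-(triisopropylsilyl)indol-3-yl]phenyl}lithium | COc1c([Li])c(OC)c(OC)c(-c2cn([Si](C(C)C)(C(C)C)C(C)C)c3ccccc23)c1OC | intermediate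
19 | racemic 1-{2,3,5,6-tetramethoxy-4-[1-(triisopropylsilyl)indol-3-yl]phenyl}prop-2-en-1-ol | C=CC(O)c1c(OC)c(OC)c(-c2cn([Si](C(C)C)(C(C)C)C(C)C)c3ccccc23)c(OC)c1OC | intermediate
20 | 1-{2,3,5,6-tetramethoxy-4-[1-(triisopropylsilyl)indol-3-yl]phenyl}prop-2-en-1-one | C=CC(=O)c1c(OC)c(OC)c(-c2cn([Si](C(C)C)(C(C)C)C(C)C)c3ccccc23)c(OC)c1OC | intermediate
21 | {(tert-butoxycarbonyl)[5-(3-methylbut-2-en-1-yl)furan-2-yl]amino}methyllithium | CC(C)=CCc1ccc(o1)N(C[Li])C(=O)OC(C)(C)C | intermediate
22 | racemic tert-butyl N-[5-(3-methylbut-2-en-1-yl)furan-2-yl]-N-(2-hydroxy-2-{2,3,5,6-tetramethoxy-4-[1-(triisopropylsilyl)indol-3-yl]phenyl}but-3-en-1-yl)carbamate | CC(C)=CCc1ccc(o1)N(C(=O)OC(C)(C)C)CC(O)(C=C)c1c(OC)c(OC)c(-c2cn([Si](C(C)C)(C(C)C)C(C)C)c3ccccc23)c(OC)c1OC | intermediate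
23 | oxa-bridged cycloadduct (N-Boc 3-aryl-3-hydroxy-5-prenyl-5,7a-epoxy-2,3,3a,4,5,7a-hexahydroindole, mixture of diastereomers) | CC(C)(C)OC(=O)N1CC(O)(c4c(OC)c(OC)c(-c5cn([Si](C(C)C)(C(C)C)C(C)C)c6ccccc56)c(OC)c4OC)C2CC3(CC=C(C)C)OC12C=C3 | intermediate
24 | racemic tert-butyl 3-hydroxy-5-(3-methylbut-2-en-1-yl)-3-{2,3,5,6-tetramethoxy-4-[1-(triisopropylsilyl)indol-3-yl]phenyl}-2,3-dihydroindole-1-carboxylate | CC(C)(C)OC(=O)N1CC(O)(c4c(OC)c(OC)c(-c5cn([Si](C(C)C)(C(C)C)C(C)C)c6ccccc56)c(OC)c4OC)c2cc(CC=C(C)C)ccc12 | intermediate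
25 | tert-butyl 5-(3-methylbut-2-en-1-yl)-3-{2,3,5,6-tetramethoxy-4-[1-(triisopropylsilyl)indol-3-yl]phenyl}indole-1-carboxylate | CC(C)(C)OC(=O)n1cc(-c4c(OC)c(OC)c(-c5cn([Si](C(C)C)(C(C)C)C(C)C)c6ccccc56)c(OC)c4OC)c2cc(CC=C(C)C)ccc12 | intermediate
26 | 3-{2,3,5,6-tetramethoxy-4-[5-(3-methylbut-2-en-1-yl)-1H-indol-3-yl]phenyl}-1-(triisopropylsilyl)indole | COc1c(OC)c(-c2c[nH]c3ccc(CC=C(C)C)cc23)c(OC)c(OC)c1-c1cn([Si](C(C)C)(C(C)C)C(C)C)c2ccccc12 | intermediate
27 | 3-[4-(1H-indol-3-yl)-2,3,5,6-tetramethoxyphenyl]-5-(3-methylbut-2-en-1-yl)-1H-indole (CNP0306547.0) | COc1c(OC)c(-c2c[nH]c3ccc(CC=C(C)C)cc23)c(OC)c(OC)c1-c1c[nH]c2ccccc12 | target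

**Step count**

Total steps: 10. Longest linear sequence: 7 steps (steps 4, 5, 6, 7, 8, 9, 10, from 11 to 27).

**Steps most likely to fail**

1. Step 9. The cycloaddition may be outrun by thermal loss of the Boc group from the uncyclised amidofuran, by ionisation and dehydration of the doubly activated tertiary carbinol, or by closure of the hydroxyl onto the Boc carbonyl. The di-ortho-substituted aryl group next to the tether may also slow the approach of the vinyl group. Partial loss of the silyl group by the water set free would do no harm, since step 10 removes it. Fallback, setting out from 16 and purchased 5-bromoindole and coming back to the route at 27: the prenylated indole is brought in ready-made by cross-coupling instead of being built from the furan. 5-Bromoindole is silylated (NaH, iPr3SiCl, THF) to 5-bromo-1-(triisopropylsilyl)indole F1. Bromine–lithium exchange (t-BuLi, THF, −78 °C) gives 5-lithio-1-(triisopropylsilyl)indole F2, which is alkylated with prenyl bromide 2 to 5-(3-methylbut-2-en-1-yl)-1-(triisopropylsilyl)indole F3. Bromination at C3 with N-bromosuccinimide in THF at −78 °C gives 3-bromo-5-(3-methylbut-2-en-1-yl)-1-(triisopropylsilyl)indole F4. Exchange with t-BuLi gives 3-lithio-5-(3-methylbut-2-en-1-yl)-1-(triisopropylsilyl)indole F5, and ZnCl2 converts it into [5-(3-methylbut-2-en-1-yl)-1-(triisopropylsilyl)indol-3-yl]zinc chloride F6. Negishi coupling of F6 with 16 (Pd2(dba)3, SPhos, THF, 65 °C) should give 3-{2,3,5,6-tetramethoxy-4-[1-(triisopropylsilyl)indol-3-yl]phenyl}-5-(3-methylbut-2-en-1-yl)-1-(triisopropylsilyl)indole F7. Treatment with Bu4NF·3H2O removes both silyl groups to give 27.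

2. Step 8. The hindered, twisted aryl ketone may divert the organolithium to conjugate addition at the unhindered vinyl terminus. The vinyl ketone may polymerise, or the alkoxide may close onto the Boc carbonyl on warming. Fallback, setting out from 16 and 10 and coming back at 22: the order of bond formation at the carbinol carbon is changed so that the organolithium meets an aldehyde. Bromine–lithium exchange of 16 (n-BuLi, THF, −78 °C) gives 18, which is formylated with DMF to 2,3,5,6-tetramethoxy-4-[1-(triisopropylsilyl)indol-3-yl]benzaldehyde F8. Addition of 21 (from 10 and n-BuLi) gives racemic tert-butyl N-(2-hydroxy-2-{2,3,5,6-tetramethoxy-4-[1-(triisopropylsilyl)indol-3-yl]phenyl}ethyl)-N-[5-(3-methylbut-2-en-1-yl)furan-2-yl]carbamate F9. Dess–Martin oxidation gives tert-butyl N-[5-(3-methylbut-2-en-1-yl)furan-2-yl]-N-(2-oxo-2-{2,3,5,6-tetramethoxy-4-[1-(triisopropylsilyl)indol-3-yl]phenyl}ethyl)carbamate F10. Addition of CH2=CHMgBr in the presence of CeCl3 (THF, −78 °C) should then give 22.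

3. Step 5. Oxidative addition into the hindered, electron-rich C–Br bond may be slow, and a second coupling at the remaining bromide may erode the yield of the mono-coupled product. Fallback, setting out from 11 and 13 and coming back at 19: the dibromide is avoided by two directed metalations. Lithiation of 11 (n-BuLi, TMEDA, THF, 0 °C) at a position flanked by two methoxy groups gives (2,3,5,6-tetramethoxyphenyl)lithium F11. ZnCl2 converts it into (2,3,5,6-tetramethoxyphenyl)zinc chloride F12, and Negishi coupling with 13 (Pd2(dba)3, SPhos) gives 3-(2,3,5,6-tetramethoxyphenyl)-1-(triisopropylsilyl)indole F13. A second lithiation at the remaining aryl hydrogen (n-BuLi, TMEDA; indole C2 is shielded by the silyl group) gives 18, and addition of acrolein 17 gives 19.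

**Further compounds**

F1 | step 9 | 5-bromo-1-(triisopropylsilyl)indole | CC(C)[Si](C(C)C)(C(C)C)n1ccc2cc(Br)ccc21
F2 | step 9 | 5-lithio-1-(triisopropylsilyl)indole | CC(C)[Si](C(C)C)(C(C)C)n1ccc2cc([Li])ccc21
F3 | step 9 | 5-(3-methylbut-2-en-1-yl)-1-(triisopropylsilyl)indole | CC(C)=CCc1ccc2c(c1)ccn2[Si](C(C)C)(C(C)C)C(C)C
F4 | step 9 | 3-bromo-5-(3-methylbut-2-en-1-yl)-1-(triisopropylsilyl)indole | CC(C)=CCc1ccc2c(c1)c(Br)cn2[Si](C(C)C)(C(C)C)C(C)C
F5 | step 9 | 3-lithio-5-(3-methylbut-2-en-1-yl)-1-(triisopropylsilyl)indole | CC(C)=CCc1ccc2c(c1)c([Li])cn2[Si](C(C)C)(C(C)C)C(C)C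
F6 | step 9 | [5-(3-methylbut-2-en-1-yl)-1-(triisopropylsilyl)indol-3-yl]zinc chloride | CC(C)=CCc1ccc2c(c1)c([Zn]Cl)cn2[Si](C(C)C)(C(C)C)C(C)C
F7 | step 9 | 3-{2,3,5,6-tetramethoxy-4-[1-(triisopropylsilyl)indol-3-yl]phenyl}-5-(3-methylbut-2-en-1-yl)-1-(triisopropylsilyl)indole | COc1c(OC)c(-c2cn([Si](C(C)C)(C(C)C)C(C)C)c3ccc(CC=C(C)C)cc23)c(OC)c(OC)c1-c1cn([Si](C(C)C)(C(C)C)C(C)C)c2ccccc12
F8 | step 8 | 2,3,5,6-tetramethoxy-4-[1-(triisopropylsilyl)indol-3-yl]benzaldehyde | O=Cc1c(OC)c(OC)c(-c2cn([Si](C(C)C)(C(C)C)C(C)C)c3ccccc23)c(OC)c1OC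
F9 | step 8 | racemic tert-butyl N-(2-hydroxy-2-{2,3,5,6-tetramethoxy-4-[1-(triisopropylsilyl)indol-3-yl]phenyl}ethyl)-N-[5-(3-methylbut-2-en-1-yl)furan-2-yl]carbamate | CC(C)=CCc1ccc(o1)N(C(=O)OC(C)(C)C)CC(O)c1c(OC)c(OC)c(-c2cn([Si](C(C)C)(C(C)C)C(C)C)c3ccccc23)c(OC)c1OC
F10 | step 8 | tert-butyl N-[5-(3-methylbut-2-en-1-yl)furan-2-yl]-N-(2-oxo-2-{2,3,5,6-tetramethoxy-4-[1-(triisopropylsilyl)indol-3-yl]phenyl}ethyl)carbamate | CC(C)=CCc1ccc(o1)N(C(=O)OC(C)(C)C)CC(=O)c1c(OC)c(OC)c(-c2cn([Si](C(C)C)(C(C)C)C(C)C)c3ccccc23)c(OC)c1OC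
F11 | step 5 | (2,3,5,6-tetramethoxyphenyl)lithium | COc1cc(OC)c(OC)c([Li])c1OC
F12 | step 5 | (2,3,5,6-tetramethoxyphenyl)zinc chloride | COc1cc(OC)c(OC)c([Zn]Cl)c1OC
F13 | step 5 | 3-(2,3,5,6-tetramethoxyphenyl)-1-(triisopropylsilyl)indole | COc1cc(OC)c(OC)c(-c2cn([Si](C(C)C)(C(C)C)C(C)C)c3ccccc23)c1OC
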